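Each quenched substrate takes one starting material and one protic impurity, so quenched substrate plus impurity stays at the impurity charge; divide the two rates and time drops out, the ratio being one. The charge beyond the impurity, the free charge F = 0.400 M, is what the quench cannot take, and initiator does not enter it.

| flask | starting material | reagent | protic impurity | initiator | remark | time |
|---|---|---|---|---|---|---|
| noon | 0.80 M (in portions, 2) | 1.5 equiv | 0.40 M | 0.95 mol% | run made earlier; portions every 6.0 h |  |
| flask | 0.80 M (in portions, 2) | 1.50 equiv | 0.400 M | 0.63 mol% | the portions of starting material follow each other after 6.0 h, the first at the start | 12 h |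

- noon (time / h: target / %, quenched substrate / %): 0.417: 2.7, 22.2; 1.33: 5.2, 33.9; 2.50: 7.0, 38.7; 4.00: 5.8, 40.0

(each reading ± 0.5 percentage points)

1. concentration of target at 12 h, in M
2. concentration of quenched substrate at 12 h, in M

- no earlier run changes the charge of initiator; that part of a forecast is a guess

In the noon run quenched substrate reads 40.0% of the charge at 4.00 h, or 0.320 M. If the new flask does the same, about 0.0800 M of impurity meets a second portion of 0.400 M, a larger amount, which makes impurity the limiting reagent. The noon run read about half of that value at 0.417 h, far less than the 6.0 h the second portion has in the flask. So for the flask reckon on 0.400 M of quenched substrate at 12 h, and treat F as a ceiling for the target side, not as a value.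

The forecast gives 0.12 M of target and 0.393 M of quenched substrate, “limited by the impurity”. The flask gives 0.0667 M of target and 0.400 M of quenched substrate.

    starting material + protic impurity → quenched substrate (k = 0.0800 L mol⁻¹ min⁻¹)
    reagent + first chain carrier → target + second chain carrier (k = 36500 L mol⁻¹ min⁻¹)
    2 first chain carrier → ended chains B (k = 4.00 × 10⁷ L mol⁻¹ s⁻¹)
    starting material + second chain carrier → by-product + first chain carrier (k = 8930 L mol⁻¹ min⁻¹)
    2 second chain carrier → ended chains A (k = 3.00 × 10⁶ L mol⁻¹ s⁻¹)
    initiator → 2 initiating radical (k = 0.00422 min⁻¹)
    target → over-reaction product (k = 0.00297 min⁻¹)
    starting material + initiating radical → capped initiator + first chain carrier (k = 11400 L mol⁻¹ s⁻¹)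

In the flask the quenched substrate lands on the reckoned 0.400 M, with impurity down to 0.0055% of its charge at 12.0 h. At that time the flask holds 29.0% of the charge as starting material, so F less what is left is 0.168 M, and target, over-reaction product and ended chains B, counted by the starting material they hold, come to 0.168 M. The neighbour flask with 1.6 mol% of initiator has the same F and gives 0.400 M of quenched substrate; with 20.6% of starting material left, F less that is 0.235 M, and the same three, counted the same way, come to 0.235 M.

The data come from a simulation with constants of no real substance; noise was put on by code.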